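**Strategy.** Everything rests on cutting the C10–C20 bond of the δ-lactone (C7(=O)–O–C20–C10–C9–C8). In the precursor, C10 is the central carbon of a cyclohexane-1,3-dione (future ring A; carbonyls at C1 and C5) attached to C9 of the finished bicyclo[3.2.1]octane, and the C8 carboxyl is a chloromethyl ester. Base closes the lactone by 6-exo-tet C-alkylation and creates the spiro quaternary C10 in one operation. Because the dione is locally symmetric, the ring closure needs no facial selectivity; C10, C1, C4 and C5 are defined afterwards by a desymmetrising reduction and substrate-controlled steps (ent-kaurane numbering throughout).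

Key step: step 8

Remark 1: locants are the ent-kaurane locants of the target: ring A = C1–C5, C10; lactone = C7(=O)–O–C20–C10–C9–C8; bicyclo[3.2.1]octane = C8, C9, C11–C16; C17 = exocyclic CH2; C18 = CH3 and C19 = CH2O on C4; C6 = CH2OH on C5.
Remark 2 (assumption): the sense of induction of the cinchona catalyst (step 1) and of the CBS catalyst (step 9) is taken from the usual models; if a first run shows the opposite sense, the pseudo-enantiomeric alkaloid or the catalyst antipode is used.
Remark 3 (assumption): in the lithium enolate of step 12 the bulky C9 arm of the spiro carbon is taken to shield its own face of C4; if the opposite face reacts, the two alkylations are run in the reverse order, as described at the end.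

Step 1
Reactants: 1 cis-cyclohex-4-ene-1,2-dicarboxylic anhydride (meso); 2 2-(trimethylsilyl)ethanol
Product: 3 (1R,6S)-6-{[2-(trimethylsilyl)ethoxy]carbonyl}cyclohex-3-ene-1-carboxylic acid (cis half-ester; free acid on the future C9, ester on the future C8)
Conditions: (DHQD)2AQN (10 mol%), 2 (3 equiv), Et2O, −20 °C
Reagents that add atoms: 2-(trimethylsilyl)ethanol (2), C[Si](C)(C)CCO
Why: Cinchona-alkaloid-catalysed desymmetrising alcoholysis of a meso anhydride differentiates the enantiotopic carbonyls and sets both ring stereocentres of the cis half-ester.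

Step 2
Reactants: 3 half-ester; 4 2,3-dibromoprop-1-ene
Product: 5 (1R,6R)-6-(2-bromoprop-2-en-1-yl)-6-{[2-(trimethylsilyl)ethoxy]carbonyl}cyclohex-3-ene-1-carboxylic acid (bromoallyl group trans to CO2H, the two carboxyl groups cis)
Conditions: LDA (2.2 equiv), THF, −78 °C; then 4, −78 → 0 °C; 1 M HCl work-up
Reagents that add atoms: 2,3-dibromoprop-1-ene (4), C=C(Br)CBr
Why: Alkylation of the dianion (carboxylate plus ester enolate at C8) with the allylic bromide should occur trans to the neighbouring C9 carboxylate, so the quaternary C8 obtains the target configuration.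

Step 3
Reactants: 5 bromoallyl acid
Product: 6 6-methylidene-1-{[2-(trimethylsilyl)ethoxy]carbonyl}bicyclo[3.2.1]octane-2-carboxylic acid (C8, C9, C13 as in the target; CO2H at C9 cis to the C7 ester and anti to the C15–C16 bridge)
Conditions: Bu3SnH (1.3 equiv, 0.02 M), AIBN (cat.), benzene, 80 °C
Reagents that add atoms: none
Why: Stork vinyl-radical cyclisation: the C16 radical formed by bromine abstraction adds 5-exo-trig to C13 of the C12=C13 alkene, the new C13 centre being fixed by the cis-1,3 bridge across ring C, and the stannane is kept concentrated enough to reduce the C12 radical before it can rearrange by the homoallyl pathway to the bicyclo[2.2.2] isomer.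

Step 4
Reactants: 7 3-methoxycyclohex-2-en-1-one; 8 N-iodosuccinimide
Product: 9 2-iodo-3-methoxycyclohex-2-en-1-one
Conditions: NIS, CH2Cl2, rt
Reagents that add atoms: N-iodosuccinimide (8), O=C1CCC(=O)N1I
Why: Electrophilic α-iodination of a vinylogous ester at its nucleophilic C2 (the enol-ether β-carbon).

Step 5
Reactants: 6 bicyclic acid; 9 2-iodo-3-methoxycyclohex-2-en-1-one
Product: 10 2-(trimethylsilyl)ethyl 2-(2-methoxy-6-oxocyclohex-1-en-1-yl)-6-methylidenebicyclo[3.2.1]octane-1-carboxylate (C9–C10 bond anti to the C15–C16 bridge, cis to the ester)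
Conditions: Ir[dF(CF3)ppy]2(dtbbpy)PF6 (1 mol%), NiCl2·glyme/dtbbpy (10 mol%), Cs2CO3, DMSO, blue LEDs, rt
Reagents that add atoms: 2-iodo-3-methoxycyclohex-2-en-1-one (9), COC1=C(I)C(=O)CCC1
Why: Metallaphotoredox decarboxylative C(sp3)–C(sp2) coupling: the C9 radical formed by oxidation and CO2 loss should be captured by the alkenyl–nickel species on the axial face anti to the C15–C16 bridge, placing C10 trans to C15 and cis to the C7 ester.

Step 6
Reactants: 10 coupled silylethyl ester; 11 chloroiodomethane
Product: 13 chloromethyl 2-(2-methoxy-6-oxocyclohex-1-en-1-yl)-6-methylidenebicyclo[3.2.1]octane-1-carboxylate, via tetrabutylammonium carboxylate 12 (not isolated)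
Conditions: TBAF (1.1 equiv), THF, 0 °C → rt; then 11 (5 equiv), rt
Reagents that add atoms: chloroiodomethane (11), ClCI
Why: Fluoride-induced fragmentation of the 2-(trimethylsilyl)ethyl ester is independent of the neopentyl hindrance, and the carboxylate is O-alkylated by SN2 at the iodine-bearing carbon of chloroiodomethane.

Step 7
Reactants: 13 chloromethyl ester; 14 water
Product: 15 chloromethyl 2-(2,6-dioxocyclohexyl)-6-methylidenebicyclo[3.2.1]octane-1-carboxylate (dione, largely enolised)
Conditions: 1 M HCl, THF, rt
Reagents that add atoms: water (14), O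
Why: Acid hydrolysis of the vinylogous ester unmasks the 1,3-dione, while the neopentyl-type chloromethyl ester should resist hydrolysis.

Step 8
Reactants: 15 dione chloromethyl ester
Product: 16 spiro-lactone dione: 7,20-lactone closed onto C10, ring A a cyclohexane-1,3-dione (C1=O, C5=O), C16=C17 methylidene, C15 still CH2
Conditions: Cs2CO3 (1.5 equiv), Bu4NI (10 mol%), DMF (0.01 M), 50 °C
Reagents that add atoms: none
Why: Cs2CO3 deprotonates the strongly acidic 2-substituted 1,3-dione and the central enolate carbon C10 displaces halide from the tethered acyloxymethyl chloride (activated by catalytic iodide) in an intramolecular SN2 reaction, forming C10–C20. The closest known reaction types are the spiroannulation of 2-substituted cyclic 1,3-diones by intramolecular C-alkylation and the C-alkylation of stabilised enolates with α-halo ethers and halomethyl esters. The δ-lactone ring (C7, O, C20, C10, C9, C8) closes in the 6-exo-tet mode, helped by the gauche arrangement of the equatorial C7 ester and the axial C9–C10 bond on ring C. No new stereocentre arises, because the C1 and C5 arms of the dione are identical, so either enolate face and either enol tautomer funnels into the single spiro compound 16. The step needs C- over O-alkylation and alkylation over acyl transfer: O-alkylation would require an eight-membered ring, the ester carbonyl is shielded by the quaternary C8, and no other acidic C–H is present.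

Step 9
Reactants: 16 spiro-lactone dione
Product: 17 (1S)-1-hydroxy-5-oxo spiro-lactone (1-OH cis to C20; C10 now a stereocentre as in the target)
Conditions: (R)-Me-CBS (20 mol%), catecholborane (1.1 equiv), toluene/CH2Cl2, −78 → −40 °C
Reagents that add atoms: none
Why: CBS desymmetrisation of a 2,2-disubstituted 1,3-dione: the catalyst fixes the carbinol as (S) and, of the two diastereotopic carbonyls, the one that can be reduced in this sense by axial hydride delivery anti to the axial C20 arm should react, giving 1-OH cis to C20; catecholborane leaves the alkene untouched.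

Step 10
Reactants: 17 hydroxy ketone; 18 tert-butyldimethylsilyl triflate
Product: 19 1-O-TBS ether of 17
Conditions: TBSOTf (1.1 equiv), 2,6-lutidine, CH2Cl2, −78 → 0 °C
Reagents that add atoms: tert-butyldimethylsilyl triflate (18), CC(C)(C)[Si](C)(C)OS(=O)(=O)C(F)(F)F
Why: Silylation of the hindered secondary alcohol with the reactive triflate blocks retro-aldol cleavage and O-alkylation in the enolate steps that follow.

Step 11
Reactants: 19 TBS ether; 20 iodomethane
Product: 21 4-methyl-5-oxo compound (C4 epimers)
Conditions: LDA (1.1 equiv), THF, −78 °C; then MeI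
Reagents that add atoms: iodomethane (20), CI
Why: Enolisation of the C5 ketone is possible only towards C4 (C10 is quaternary) and the lithium enolate is methylated; the C4 configuration is irrelevant because C4 is planarised again in step 12.

Step 12
Reactants: 21 4-methyl ketone; 22 (triisopropylsiloxy)methyl chloride (TOM-Cl)
Product: 23 ketone with quaternary C4 (CH3-18 trans to C20, CH2OTIPS-19 cis to C20)
Conditions: LDA, THF, −78 °C; then TOM-Cl, −78 → −20 °C
Reagents that add atoms: (triisopropylsiloxy)methyl chloride (22), ClCO[Si](C(C)C)(C(C)C)C(C)C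
Why: C-alkylation of the tetrasubstituted C4=C5 lithium enolate with an α-chloro ether (as with BOM-Cl) should take place anti to the bulky bicyclic C9 arm of the neighbouring spiro carbon, which is expected to sit pseudoaxial to avoid A(1,2) strain with the O–Li group, i.e. on the C20 face, which makes C19 cis to C20.

Step 13
Reactants: 23 quaternary ketone; 24 trimethylsulfonium iodide
Product: 25 C5 spiro-epoxide (C5–C6 oxirane, either C5 epimer)
Conditions: Me3S+ I−, KHMDS, THF, 0 °C → rt
Reagents that add atoms: trimethylsulfonium iodide (24), C[S+](C)C.[I-]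
Why: Corey–Chaykovsky epoxidation: the small sulfonium ylide adds to the non-enolisable C5 ketone and closes the oxirane, and both epimers are usable because C5 is planarised in step 15.

Step 14
Reactants: 25 spiro-epoxide; 26 acetic anhydride
Product: 28 1,19-diacetate spiro-epoxide, via diol 27 (not isolated)
Conditions: TBAF, AcOH, THF, 50 °C; then Ac2O, Et3N, DMAP, rt
Reagents that add atoms: acetic anhydride (26), CC(=O)OC(C)=O
Why: Buffered fluoride cleaves both silyl ethers without letting the C19 or C1 alkoxide attack the neighbouring epoxide, and the two hydroxyls are acetylated in the same flask.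

Step 15
Reactants: 28 diacetate epoxide
Product: 29 1,19-diacetoxy-6-hydroxy spiro-lactone with 16(17)-ene and C15H2 (H-5 cis to CH3-18; C6 cis to C19 and C20)
Conditions: Cp2TiCl2 (20 mol%), Mn, 2,4,6-collidine·HCl, cyclohexa-1,4-diene, THF, rt
Reagents that add atoms: none
Why: Titanocene(III)-mediated reductive epoxide opening (Nugent–RajanBabu type) gives the tertiary C5 radical and the C6–O–Ti alkoxide, and hydrogen-atom transfer from cyclohexadiene should occur axially on the face anti to the two axial CH2O groups (C19, C20), setting C5 with C6 equatorial.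

Step 16
Reactants: 29 6-alcohol; 30 tert-butyl hydroperoxide
Product: 31 15-hydroxy compound (C15 epimers)
Conditions: SeO2 (0.5 equiv), TBHP, CH2Cl2, rt
Reagents that add atoms: tert-butyl hydroperoxide (30), CC(C)(C)OO
Why: Selenium dioxide allylic hydroxylation (ene reaction, then [2,3]-shift) attacks C15, the only allylic CH2 of the 1,1-disubstituted alkene, since C13 is a bridgehead.

Step 17
Reactants: 31 15-hydroxy compound
Product: 32 target, CNP0105570.2
Conditions: MnO2 (excess), CH2Cl2, rt
Reagents that add atoms: none
Why: MnO2 oxidises the allylic C15 alcohol to the enone and leaves the saturated primary C6 alcohol untouched.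

**Compound list**

1 | cis-cyclohex-4-ene-1,2-dicarboxylic anhydride (meso) | O=C1OC(=O)[C@@H]2CC=CC[C@H]12 | starting material
2 | 2-(trimethylsilyl)ethanol | C[Si](C)(C)CCO | starting material
3 | (1R,6S)-6-{[2-(trimethylsilyl)ethoxy]carbonyl}cyclohex-3-ene-1-carboxylic acid | C[Si](C)(C)CCOC(=O)[C@H]1CC=CC[C@H]1C(=O)O | intermediate
4 | 2,3-dibromoprop-1-ene | C=C(Br)CBr | starting material
5 | (1R,6R)-6-(2-bromoprop-2-en-1-yl)-6-{[2-(trimethylsilyl)ethoxy]carbonyl}cyclohex-3-ene-1-carboxylic acid | C=C(Br)C[C@]1(C(=O)OCC[Si](C)(C)C)CC=CC[C@H]1C(=O)O | intermediate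
6 | 6-methylidene-1-{[2-(trimethylsilyl)ethoxy]carbonyl}bicyclo[3.2.1]octane-2-carboxylic acid (C8, C9, C13 as in the target) | C=C1C[C@]2(C(=O)OCC[Si](C)(C)C)C[C@H]1CC[C@H]2C(=O)O | intermediate
7 | 3-methoxycyclohex-2-en-1-one | COC1=CC(=O)CCC1 | starting material
8 | N-iodosuccinimide | O=C1CCC(=O)N1I | starting material
9 | 2-iodo-3-methoxycyclohex-2-en-1-one | COC1=C(I)C(=O)CCC1 | intermediate
10 | 2-(trimethylsilyl)ethyl 2-(2-methoxy-6-oxocyclohex-1-en-1-yl)-6-methylidenebicyclo[3.2.1]octane-1-carboxylate | C=C1C[C@]2(C(=O)OCC[Si](C)(C)C)C[C@H]1CC[C@H]2C3=C(OC)CCCC3=O | intermediate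
11 | chloroiodomethane | ClCI | starting material
12 | tetrabutylammonium 2-(2-methoxy-6-oxocyclohex-1-en-1-yl)-6-methylidenebicyclo[3.2.1]octane-1-carboxylate | C=C1C[C@]2(C(=O)[O-])C[C@H]1CC[C@H]2C3=C(OC)CCCC3=O.CCCC[N+](CCCC)(CCCC)CCCC | intermediate (not isolated)
13 | chloromethyl 2-(2-methoxy-6-oxocyclohex-1-en-1-yl)-6-methylidenebicyclo[3.2.1]octane-1-carboxylate | C=C1C[C@]2(C(=O)OCCl)C[C@H]1CC[C@H]2C3=C(OC)CCCC3=O | intermediate
14 | water | O | starting material
15 | chloromethyl 2-(2,6-dioxocyclohexyl)-6-methylidenebicyclo[3.2.1]octane-1-carboxylate | C=C1C[C@]2(C(=O)OCCl)C[C@H]1CC[C@H]2C3C(=O)CCCC3=O | intermediate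
16 | spiro-lactone dione (7,20-lactone; C1=O, C5=O; 16(17)-ene) | C=C1C[C@]23C[C@H]1CC[C@H]2C4(COC3=O)C(=O)CCCC4=O | intermediate
17 | (1S)-1-hydroxy-5-oxo spiro-lactone | C=C1C[C@]23C[C@H]1CC[C@H]2[C@]4(COC3=O)[C@@H](O)CCCC4=O | intermediate
18 | tert-butyldimethylsilyl trifluoromethanesulfonate | CC(C)(C)[Si](C)(C)OS(=O)(=O)C(F)(F)F | starting material
19 | 1-O-TBS-5-oxo spiro-lactone | C=C1C[C@]23C[C@H]1CC[C@H]2[C@]4(COC3=O)[C@@H](O[Si](C)(C)C(C)(C)C)CCCC4=O | intermediate
20 | iodomethane | CI | starting material
21 | 1-O-TBS-4-methyl-5-oxo spiro-lactone (C4 epimers) | C=C1C[C@]23C[C@H]1CC[C@H]2[C@]4(COC3=O)[C@@H](O[Si](C)(C)C(C)(C)C)CCC(C)C4=O | intermediate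
22 | (triisopropylsiloxy)methyl chloride | ClCO[Si](C(C)C)(C(C)C)C(C)C | starting material
23 | 1-O-TBS-19-O-TIPS-5-oxo spiro-lactone with quaternary C4 | C=C1C[C@]23C[C@H]1CC[C@H]2[C@]4(COC3=O)[C@@H](O[Si](C)(C)C(C)(C)C)CC[C@@](C)(CO[Si](C(C)C)(C(C)C)C(C)C)C4=O | intermediate
24 | trimethylsulfonium iodide | C[S+](C)C.[I-] | starting material
25 | 1-O-TBS-19-O-TIPS C5 spiro-epoxide (either C5 epimer) | C=C1C[C@]23C[C@H]1CC[C@H]2[C@]4(COC3=O)[C@@H](O[Si](C)(C)C(C)(C)C)CC[C@@](C)(CO[Si](C(C)C)(C(C)C)C(C)C)C45CO5 | intermediate
26 | acetic anhydride | CC(=O)OC(C)=O | starting material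
27 | 1,19-diol C5 spiro-epoxide | C=C1C[C@]23C[C@H]1CC[C@H]2[C@]4(COC3=O)[C@@H](O)CC[C@@](C)(CO)C45CO5 | intermediate (not isolated)
28 | 1,19-diacetate C5 spiro-epoxide | C=C1C[C@]23C[C@H]1CC[C@H]2[C@]4(COC3=O)[C@@H](OC(C)=O)CC[C@@](C)(COC(C)=O)C45CO5 | intermediate
29 | 1,19-diacetoxy-6-hydroxy spiro-lactone, 16(17)-ene, C15H2 | C=C1C[C@]23C[C@H]1CC[C@H]2[C@]4(COC3=O)[C@@H](OC(C)=O)CC[C@@](C)(COC(C)=O)[C@H]4CO | intermediate
30 | tert-butyl hydroperoxide | CC(C)(C)OO | starting material
31 | 1,19-diacetoxy-6,15-dihydroxy spiro-lactone, 16(17)-ene (C15 epimers) | C=C1C(O)[C@]23C[C@H]1CC[C@H]2[C@]4(COC3=O)[C@@H](OC(C)=O)CC[C@@](C)(COC(C)=O)[C@H]4CO | intermediate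
32 | CNP0105570.2 | C=C1C(=O)[C@]23C[C@H]1CC[C@H]2[C@]1(COC3=O)[C@@H](OC(C)=O)CC[C@@](C)(COC(C)=O)[C@H]1CO | target

**Step count.** 17 steps in total; longest linear sequence 16 steps (steps 1–3 and 5–17; step 4 is a one-step branch).

**Steps most likely to fail**

Risk 1, step 5. The C9 radical is flanked by the quaternary C8 and must meet a tetrasubstituted alkenyl–nickel species. Capture may be too slow, so that protodecarboxylation or reduction of 9 takes over, and facial selectivity at C9 may be incomplete. The fallback for step 5 leaves photoredox chemistry and sets out from 6. N-Hydroxyphthalimide and DIC should convert 6 into the N-hydroxyphthalimide ester of 6 F1. F1 is then coupled with 9 by thermal nickel-catalysed reductive cross-electrophile coupling (NiBr2·dme, dtbbpy, Zn, DMA), which comes back to the route at 10. A minor C9 epimer would be only a separable diastereomer, because C8 and C13 are already fixed.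

Risk 2, step 12. The conformation of ring A at the enolate stage is not secure, so the second electrophile may enter on the C9 face instead of the C20 face, and the hindered enolate may be O-alkylated. The fallback for step 12 sets out from 19 and exchanges the order of the two alkylations, so that the group introduced last is the one that must sit on the preferred face. LDA/TOM-Cl should give the 4-(triisopropylsiloxymethyl)-5-oxo compound F2 (C4 epimers). LDA/MeI, kept at −78 °C to avoid β-elimination of the silyloxide, is then the stereodetermining second alkylation and comes back to the route at 23.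

Risk 3, step 13. The C5 ketone lies between two quaternary carbons and the sulfur ylide may simply not add. The fallback for step 13 sets out from 23 and uses a samarium carbenoid, which is chemoselective for ketones over esters. Sm/CH2I2 in THF should give the 5-hydroxy-5-(iodomethyl) compound F3, which K2CO3 in MeOH at 0 °C closes to the epoxide, coming back to the route at 25.

**Further compounds**

F1 | step 5 | 1,3-dioxoisoindolin-2-yl ester of 6 (N-hydroxyphthalimide ester at the C9 carboxyl) | C=C1C[C@]2(C(=O)OCC[Si](C)(C)C)C[C@H]1CC[C@H]2C(=O)ON3C(=O)c4ccccc4C3=O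
F2 | step 12 | 1-O-TBS-4-(triisopropylsiloxymethyl)-5-oxo spiro-lactone (C4 epimers) | C=C1C[C@]23C[C@H]1CC[C@H]2[C@]4(COC3=O)[C@@H](O[Si](C)(C)C(C)(C)C)CCC(CO[Si](C(C)C)(C(C)C)C(C)C)C4=O
F3 | step 13 | 1-O-TBS-19-O-TIPS-5-hydroxy-5-(iodomethyl) spiro-lactone | C=C1C[C@]23C[C@H]1CC[C@H]2[C@]4(COC3=O)[C@@H](O[Si](C)(C)C(C)(C)C)CC[C@@](C)(CO[Si](C(C)C)(C(C)C)C(C)C)C4(O)CI
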